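The data are simulated for substances that don't exist.

The vessel is stirred, keeps its volume and temperature, and takes the starting complex in equal portions while the gas is held; I want three amounts from it.

common to all: gas 20 mM (held)

| flask | starting complex | remark | time |
|---|---|---|---|
| zeta | 0.17 M (in portions, 3) | run made earlier; portions every 4.0 min |  |
| gamma | 0.66 M (in portions, 3) | run made earlier; portions every 4.0 min |  |
| flask | 0.33 M (in portions, 3) | the portions of starting complex follow each other after 4.0 min, the first at the start | 12 min |

- zeta (time / min: complex with one exchanged / %, complex with two exchanged / %): 2.00: 24, 5; 4.00: 26, 0; 6.00: 52, 5; 8.00: 57, 8; 10.0: 74, 13; 12.0: 80, 16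
- gamma (time / min: complex with one exchanged / %, complex with two exchanged / %): 2.00: 22, 0; 4.00: 30, 4; 6.00: 49, 5; 8.00: 55, 8; 10.0: 77, 11; 12.0: 80, 19

(readings scatter by 2 percentage points)

1. amount of complex with one exchanged in the flask at 12 min, in percent of the starting complex charged
2. amount of complex with two exchanged in the flask at 12 min, in percent of the starting complex charged
3. amount of starting complex in the flask at 12 min, in percent of the starting complex charged

Does the charge matter? From zeta to gamma, c(starting complex) grows by a factor of 3.88, yet at 12.0 min the two-exchanged readings differ by 3 percentage points and the one-exchanged readings are both 80%, against a scatter of 2 points. So I carry the percentages over to this flask, whose charge of 0.33 M lies between theirs, and treat each step as pseudo-first-order in complex.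

How fast does the one-exchanged complex go on? If the two-exchanged amount grows at a constant share of the one-exchanged amount per minute, integrating gives that amount as the share times the area under the one-exchanged curve. Trapezoids give an area of 5.46 min in zeta and 5.46 min in gamma. The mean two-exchanged reading at 12.0 min is 17.5%. Dividing it by the area gives my second-exchange clock, the share of one-exchanged complex going on per minute, read as 0.0321 min⁻¹.

What stands at 12 min? I commit to the mean readings, 80.0% one exchanged and 17.5% two exchanged, which leaves 2.50% starting complex.

The forecast says 81%, 17% and 2%, expecting this flask to “follow the same percentage curves”, and its one-exchanged figure stands 1 point above mine.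

The flask gives 79.3% one exchanged, 17.7% two exchanged and 3.01% starting complex.

    starting complex + incoming ligand → leaving ligand + complex with one exchanged (k = 0.540 M⁻¹ s⁻¹)
    complex with one exchanged + incoming ligand → leaving ligand + complex with two exchanged (k = 0.0270 M⁻¹ s⁻¹)
    gas ⇌ incoming ligand, rate k3*(csat - [incoming ligand]) (kL = 0.730 s⁻¹)

On a repeat, watch the one-exchanged complex past 12 min: at 12.0 min this flask makes it at 0.766 times the rate at which it is used up, each step taken net. This flask has 82.3% not yet twice exchanged at 12 min. Running the clock on for 18.0 min multiplies that by 0.562 and gives 46.3%. Read at 30 min, the same flask holds 0% starting complex, 53.8% two exchanged and 46.2% one exchanged.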